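## Retrosynthetic overview

1. **21 ⇒ 19 (key step, C5–O):** the acetate is installed last by a copper-catalysed, stereoconvergent allylic acetoxylation (new) of the C5-epimeric allylic alcohols, which fixes C5 and keeps the 4(15)-methylene.
2. **19 ⇒ 18 (C4–C5):** Nozaki–Hiyama–Kishi closure of the ten-membered carbocycle, the third and last ring.
3. **18 ⇒ 13 ⇒ 12 + 5:** the γ-lactone (second ring) closes by O6–C12 lactonisation after O8 tigloylation; C7–C8 comes from an indium Barbier coupling.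
4. **12 ⇒ 6 + 7:** the C10–O bond is set by Sharpless epoxidation then hydride opening; C2–C3 by copper-acetylide alkylation.
5. **5 ⇒ 1:** D-mannitol diacetonide supplies C5–C7 with C6–O held in a dioxolane (first ring, temporary); Morita–Baylis–Hillman reaction and bromination add C11–C13.

Atom labels C1–C15 are germacrane numbers (lactone O on C6, tiglate on C8, tertiary OH on C10, acetate on C5).

Assumption: 4, 19 and 20 are handled as epimer mixtures at the single centre named in the compound list; every other numbered compound is one stereoisomer.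

## Route

Step 1
Reactants: 1 1,2:5,6-di-O-isopropylidene-D-mannitol
Product: 2 (4R)-2,2-dimethyl-1,3-dioxolane-4-carbaldehyde
Conditions: NaIO4, sat. aq. NaHCO3, CH2Cl2, 20 °C
Reagents that add atoms: none
Why: Malaprade glycol cleavage of the free 3,4-diol gives two equivalents of the aldehyde and leaves the acetal-protected stereocentre (future C6) untouched.

Step 2
Reactants: 2 (4R)-2,2-dimethyl-1,3-dioxolane-4-carbaldehyde; 3 methyl acrylate
Product: 4 methyl 2-{[(4R)-2,2-dimethyl-1,3-dioxolan-4-yl](hydroxy)methyl}prop-2-enoate (both carbinol epimers)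
Conditions: DABCO (0.5 equiv), 1,4-dioxane–H2O (1:1), 20 °C, 48 h
Reagents that add atoms: none
Why: Morita–Baylis–Hillman reaction of the activated α-alkoxy aldehyde attaches the acrylate (C11–C13) to the future C7; the new carbinol forms as a mixture that does not matter because step 3 erases it.

Step 3
Reactants: 4 methyl 2-{[(4R)-2,2-dimethyl-1,3-dioxolan-4-yl](hydroxy)methyl}prop-2-enoate
Product: 5 methyl (2Z)-2-(bromomethyl)-3-[(4S)-2,2-dimethyl-1,3-dioxolan-4-yl]prop-2-enoate
Conditions: NBS, Me2S, CH2Cl2, 0 → 20 °C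
Reagents that add atoms: N-bromosuccinimide, O=C1CCC(=O)N1Br
Why: Corey–Kim-type bromosulfonium activation of the allylic alcohol followed by SN2′ return of bromide gives the conjugated, thermodynamically preferred Z allylic bromide without touching the dioxolane stereocentre.

Step 4
Reactants: 6 (2E)-3-methylpent-2-en-4-yn-1-ol; 7 2,3-dibromoprop-1-ene
Product: 8 (2E)-7-bromo-3-methylocta-2,7-dien-4-yn-1-ol
Conditions: CuI (10 mol %), K2CO3, Bu4NI (10 mol %), DMF, 20 °C
Reagents that add atoms: none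
Why: copper-acetylide alkylation (SN2 at the allylic CH2Br; the vinylic C–Br bond is inert) forms C2–C3 and brings in the 2-bromoallyl unit needed for ring closure.

Step 5
Reactants: 8 (2E)-7-bromo-3-methylocta-2,7-dien-4-yn-1-ol
Product: 9 [(2S,3S)-3-(4-bromopent-4-en-1-yn-1-yl)-3-methyloxiran-2-yl]methanol
Conditions: Ti(OiPr)4 (10 mol %), L-(+)-diethyl tartrate (12 mol %), t-BuOOH, 4 Å molecular sieves, CH2Cl2, −20 °C
Reagents that add atoms: tert-butyl hydroperoxide, CC(C)(C)OO
Why: Sharpless asymmetric epoxidation; with L-(+)-tartrate the E allylic alcohol is epoxidised on the face that gives the 2S,3S epoxide (the same sense as geraniol), which fixes the C–O bond of the future C10.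

Step 6
Reactants: 9 [(2S,3S)-3-(4-bromopent-4-en-1-yn-1-yl)-3-methyloxiran-2-yl]methanol
Product: 11 (3R,4E)-7-bromo-3-methylocta-4,7-diene-1,3-diol, via alkynyl diol 10 (not isolated)
Conditions: NaAlH2(OCH2CH2OMe)2 (3.5 equiv), THF, 0 → 20 °C; aq. potassium sodium tartrate work-up
Reagents that add atoms: none
Why: hydride is delivered from the primary alkoxyaluminate to C2 of the 2,3-epoxy alcohol (regioselective opening to the 1,3-diol, the quaternary C–O bond is retained), and the tertiary propargylic alkoxyaluminate then effects trans-hydroalumination to the E alkene.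

Step 7
Reactants: 11 (3R,4E)-7-bromo-3-methylocta-4,7-diene-1,3-diol
Product: 12 (3R,4E)-7-bromo-3-hydroxy-3-methylocta-4,7-dienal
Conditions: TEMPO (10 mol %), PhI(OAc)2, CH2Cl2, 20 °C
Reagents that add atoms: none
Why: oxoammonium (TEMPO) oxidation is selective for the primary alcohol and neutral enough to keep the β-hydroxy aldehyde from eliminating; no stereocentre is touched.

Step 8
Reactants: 12 (3R,4E)-7-bromo-3-hydroxy-3-methylocta-4,7-dienal; 5 methyl (2Z)-2-(bromomethyl)-3-[(4S)-2,2-dimethyl-1,3-dioxolan-4-yl]prop-2-enoate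
Product: 13 methyl (3R,4R,6R,7E)-10-bromo-3-[(4S)-2,2-dimethyl-1,3-dioxolan-4-yl]-4,6-dihydroxy-6-methyl-2-methylideneundeca-7,10-dienoate
Conditions: indium metal powder (In, 1.5 equiv), THF–H2O (1:1), 20 °C
Reagents that add atoms: none
Why: Barbier allylation through the γ-carbon of the allylindium in a chair transition state, in which the Z γ-substituent gives the 7,8-syn adduct, the aldehyde adds to C7 anti to the allylic dioxolane C–O bond (A1,3-strain model), and indium chelation by the free C10 hydroxyl favours the 8,10-anti carbinol, so reagent and substrate control are matched.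

Step 9
Reactants: 13 methyl (3R,4R,6R,7E)-10-bromo-3-[(4S)-2,2-dimethyl-1,3-dioxolan-4-yl]-4,6-dihydroxy-6-methyl-2-methylideneundeca-7,10-dienoate; 14 tiglic acid
Product: 15 methyl (3R,4R,6R,7E)-10-bromo-3-[(4S)-2,2-dimethyl-1,3-dioxolan-4-yl]-6-hydroxy-6-methyl-2-methylidene-4-{[(2E)-2-methylbut-2-enoyl]oxy}undeca-7,10-dienoate
Conditions: DCC, DMAP (20 mol %), CH2Cl2, 0 → 20 °C
Reagents that add atoms: none
Why: Steglich esterification acylates only the secondary C8 hydroxyl (the tertiary C10 hydroxyl is inert), with retention at C8 and without isomerising the tiglate.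

Step 10
Reactants: 15 methyl (3R,4R,6R,7E)-10-bromo-3-[(4S)-2,2-dimethyl-1,3-dioxolan-4-yl]-6-hydroxy-6-methyl-2-methylidene-4-{[(2E)-2-methylbut-2-enoyl]oxy}undeca-7,10-dienoate
Product: 17 (1R,3R,4E)-7-bromo-3-hydroxy-1-[(2S,3R)-2-(hydroxymethyl)-4-methylidene-5-oxooxolan-3-yl]-3-methylocta-4,7-dien-1-yl (2E)-2-methylbut-2-enoate, via diol ester 16 (not isolated)
Conditions: AcOH–H2O (4:1), 40 °C; then PPTS (10 mol %), toluene, 50 °C
Reagents that add atoms: none
Why: acetal hydrolysis frees the 5,6-diol and the C6 hydroxyl closes the five-membered lactone by transesterification (preferred over the six-membered ring through O5; O8 is blocked as the tiglate), with all stereocentres retained.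

Step 11
Reactants: 17 (1R,3R,4E)-7-bromo-3-hydroxy-1-[(2S,3R)-2-(hydroxymethyl)-4-methylidene-5-oxooxolan-3-yl]-3-methylocta-4,7-dien-1-yl (2E)-2-methylbut-2-enoate
Product: 18 (1R,3R,4E)-7-bromo-1-[(2S,3R)-2-formyl-4-methylidene-5-oxooxolan-3-yl]-3-hydroxy-3-methylocta-4,7-dien-1-yl (2E)-2-methylbut-2-enoate
Conditions: TEMPO (20 mol %), PhI(OAc)2, CH2Cl2, 20 °C
Reagents that add atoms: none
Why: TEMPO oxidation converts the only primary alcohol into the C5 aldehyde under neutral conditions that do not epimerise the adjacent C6 centre or touch the tertiary alcohol.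

Step 12
Reactants: 18 (1R,3R,4E)-7-bromo-1-[(2S,3R)-2-formyl-4-methylidene-5-oxooxolan-3-yl]-3-hydroxy-3-methylocta-4,7-dien-1-yl (2E)-2-methylbut-2-enoate
Product: 19 (3aR,4R,6R,7E,11aS)-6,11-dihydroxy-6-methyl-3,10-dimethylidene-2-oxo-2,3,3a,4,5,6,9,10,11,11a-decahydrocyclodeca[b]furan-4-yl (2E)-2-methylbut-2-enoate (both C11 epimers; C11 is germacrane C5)
Conditions: CrCl2 (8 equiv), NiCl2 (10 mol %), DMSO–THF (3:1), 0.002 M, slow addition, 20 °C
Reagents that add atoms: none
Why: Nozaki–Hiyama–Kishi coupling, in which the alkenylchromium formed from the vinyl bromide adds chemoselectively to the aldehyde under high dilution and closes the ten-membered ring with the exocyclic methylene in place; C5 forms as an epimer mixture (Felkin–Anh addition anti to the C6–O bond should favour 5R), which is acceptable because step 13 erases this centre.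

Step 13
Reactants: 19 (3aR,4R,6R,7E,11aS)-6,11-dihydroxy-6-methyl-3,10-dimethylidene-2-oxo-2,3,3a,4,5,6,9,10,11,11a-decahydrocyclodeca[b]furan-4-yl (2E)-2-methylbut-2-enoate (both C11 epimers)
Product: 21 (3aR,4R,6R,7E,11S,11aS)-11-(acetyloxy)-6-hydroxy-6-methyl-3,10-dimethylidene-2-oxo-2,3,3a,4,5,6,9,10,11,11a-decahydrocyclodeca[b]furan-4-yl (2E)-2-methylbut-2-enoate (CNP0323375.1), via allylic phosphate 20 (not isolated)
Conditions: ClP(O)(OEt)2, Et3N, DMAP (10 mol %), CH2Cl2, 0 °C; then CuOAc (20 mol %), 4,4′-di-tert-butyl-2,2′-bipyridine (24 mol %), KOAc, 18-crown-6 (20 mol %), THF, 20 °C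
Reagents that add atoms: potassium acetate, CC(=O)[O-].[K+]
Why: Proposed new method: after selective phosphorylation of the secondary allylic hydroxyl, CuOAc/bipyridine is expected to add to either phosphate epimer by anti-SN2′ oxidative addition, giving one σ-allyl trivalent-copper acetate (Cu on C15, C4=C5 in the ring) in which C5 is no longer a stereocentre; the C–O bond then forms by the seven-membered pericyclic reductive elimination of the Kharasch–Sosnovsky reaction, which returns oxygen to the more substituted terminus C5, restores the 4(15)-methylene and delivers acetate from copper to the exposed outer face of the ring alkene (the face peracids use in germacranolides), giving 5S from both epimers; closest known reaction types: Kharasch–Sosnovsky allylic acyloxylation and copper-catalysed SN2′ substitution of allylic phosphates.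

## Compound list

1 | 1,2:5,6-di-O-isopropylidene-D-mannitol | CC1(C)OC[C@@H](O1)[C@@H](O)[C@H](O)[C@H]2COC(C)(C)O2 | starting material
2 | (4R)-2,2-dimethyl-1,3-dioxolane-4-carbaldehyde | O=C[C@H]1COC(C)(C)O1 | intermediate
3 | methyl acrylate | C=CC(=O)OC | starting material
4 | methyl 2-{[(4R)-2,2-dimethyl-1,3-dioxolan-4-yl](hydroxy)methyl}prop-2-enoate (both carbinol epimers) | COC(=O)C(=C)C(O)[C@H]1COC(C)(C)O1 | intermediate
5 | methyl (2Z)-2-(bromomethyl)-3-[(4S)-2,2-dimethyl-1,3-dioxolan-4-yl]prop-2-enoate | COC(=O)/C(CBr)=C/[C@H]1COC(C)(C)O1 | intermediate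
6 | (2E)-3-methylpent-2-en-4-yn-1-ol | OC/C=C(C)/C#C | starting material
7 | 2,3-dibromoprop-1-ene | C=C(Br)CBr | starting material
8 | (2E)-7-bromo-3-methylocta-2,7-dien-4-yn-1-ol | OC/C=C(C)/C#CCC(Br)=C | intermediate
9 | [(2S,3S)-3-(4-bromopent-4-en-1-yn-1-yl)-3-methyloxiran-2-yl]methanol | OC[C@@H]1O[C@@]1(C)C#CCC(Br)=C | intermediate
10 | (3R)-7-bromo-3-methyloct-7-en-4-yne-1,3-diol | OCC[C@@](C)(O)C#CCC(Br)=C | intermediate
11 | (3R,4E)-7-bromo-3-methylocta-4,7-diene-1,3-diol | OCC[C@@](C)(O)/C=C/CC(Br)=C | intermediate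
12 | (3R,4E)-7-bromo-3-hydroxy-3-methylocta-4,7-dienal | O=CC[C@@](C)(O)/C=C/CC(Br)=C | intermediate
13 | methyl (3R,4R,6R,7E)-10-bromo-3-[(4S)-2,2-dimethyl-1,3-dioxolan-4-yl]-4,6-dihydroxy-6-methyl-2-methylideneundeca-7,10-dienoate | COC(=O)C(=C)[C@@H]([C@H]1COC(C)(C)O1)[C@H](O)C[C@@](C)(O)/C=C/CC(Br)=C | intermediate
14 | tiglic acid, (2E)-2-methylbut-2-enoic acid | C/C=C(\C)C(=O)O | starting material
15 | methyl (3R,4R,6R,7E)-10-bromo-3-[(4S)-2,2-dimethyl-1,3-dioxolan-4-yl]-6-hydroxy-6-methyl-2-methylidene-4-{[(2E)-2-methylbut-2-enoyl]oxy}undeca-7,10-dienoate | COC(=O)C(=C)[C@@H]([C@H]1COC(C)(C)O1)[C@H](OC(=O)/C(C)=C/C)C[C@@](C)(O)/C=C/CC(Br)=C | intermediate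
16 | methyl (3S,4R,6R,7E)-10-bromo-3-[(1S)-1,2-dihydroxyethyl]-6-hydroxy-6-methyl-2-methylidene-4-{[(2E)-2-methylbut-2-enoyl]oxy}undeca-7,10-dienoate | COC(=O)C(=C)[C@@H]([C@H](O)CO)[C@H](OC(=O)/C(C)=C/C)C[C@@](C)(O)/C=C/CC(Br)=C | intermediate
17 | (1R,3R,4E)-7-bromo-3-hydroxy-1-[(2S,3R)-2-(hydroxymethyl)-4-methylidene-5-oxooxolan-3-yl]-3-methylocta-4,7-dien-1-yl (2E)-2-methylbut-2-enoate | C=C1C(=O)O[C@H](CO)[C@H]1[C@H](OC(=O)/C(C)=C/C)C[C@@](C)(O)/C=C/CC(Br)=C | intermediate
18 | (1R,3R,4E)-7-bromo-1-[(2S,3R)-2-formyl-4-methylidene-5-oxooxolan-3-yl]-3-hydroxy-3-methylocta-4,7-dien-1-yl (2E)-2-methylbut-2-enoate | C=C1C(=O)O[C@H](C=O)[C@H]1[C@H](OC(=O)/C(C)=C/C)C[C@@](C)(O)/C=C/CC(Br)=C | intermediate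
19 | (3aR,4R,6R,7E,11aS)-6,11-dihydroxy-6-methyl-3,10-dimethylidene-2-oxo-2,3,3a,4,5,6,9,10,11,11a-decahydrocyclodeca[b]furan-4-yl (2E)-2-methylbut-2-enoate (both C11 epimers) | C=C1C(=O)O[C@H]2[C@H]1[C@H](OC(=O)/C(C)=C/C)C[C@@](C)(O)/C=C/CC(=C)C2O | intermediate
20 | (3aR,4R,6R,7E,11aS)-11-[(diethoxyphosphoryl)oxy]-6-hydroxy-6-methyl-3,10-dimethylidene-2-oxo-2,3,3a,4,5,6,9,10,11,11a-decahydrocyclodeca[b]furan-4-yl (2E)-2-methylbut-2-enoate (both C11 epimers) | C=C1C(=O)O[C@H]2[C@H]1[C@H](OC(=O)/C(C)=C/C)C[C@@](C)(O)/C=C/CC(=C)C2OP(=O)(OCC)OCC | intermediate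
21 | (3aR,4R,6R,7E,11S,11aS)-11-(acetyloxy)-6-hydroxy-6-methyl-3,10-dimethylidene-2-oxo-2,3,3a,4,5,6,9,10,11,11a-decahydrocyclodeca[b]furan-4-yl (2E)-2-methylbut-2-enoate (CNP0323375.1) | C=C1C(=O)O[C@H]2[C@H]1[C@H](OC(=O)/C(C)=C/C)C[C@@](C)(O)/C=C/CC(=C)[C@@H]2OC(C)=O | target

## Step count and risks

Total steps: 13. Longest linear sequence: 10 steps (6 → 8 → 9 → 11 → 12 → 13 → 15 → 17 → 18 → 19 → 21); the branch from 1 to 5 is 3 steps.

The three steps most likely to fail are 13, 12 and 8.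

**Step 13 (proposed new copper-catalysed acetoxylation).** The oxidative addition of CuOAc to the phosphate may be slow, or the acetate may return to the wrong face or to C15. The fallback uses only known chemistry, sets out from 19 and comes back at 21. The two epimers of 19 are separated by chromatography. The 11S alcohol F4 is acetylated with retention (Ac2O, DMAP, pyridine, CH2Cl2, 0 °C). The 11R alcohol F5 is converted with inversion by a Mitsunobu reaction with acetic acid (AcOH, PPh3, DIAD, THF, 0 °C). Both give 21.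

**Step 12 (ring closure).** The vinyl bromide may be sluggish towards NiCl2/CrCl2, or oligomers may form. The fallback sets out from 17 and comes back at 19, closing the same bond with boron and rhodium instead of chromium. Miyaura borylation of the vinyl bromide of 17 (B2pin2, PdCl2(PPh3)2, PPh3, KOPh, toluene, 50 °C) gives the alkenyl pinacolboronate alcohol F2. TEMPO/PhI(OAc)2 oxidation gives the boronate aldehyde F3. Rhodium-catalysed intramolecular 1,2-addition of the alkenylboronate to the aldehyde ([Rh(OH)(cod)]2, P(t-Bu)3, 1,4-dioxane–H2O, 20 °C, high dilution) then gives 19 as its epimer mixture.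

**Step 8 (Barbier coupling).** Three stereochemical elements are set at once, and the C8 carbinol is the least secure. The fallback sets out from 12 and 5 and comes back at 15. If the coupling gives mainly the 7,8-anti carbinol, the C4 epimer of 13 F1 (the usual sense when CrCl2 in THF replaces indium), C8 is corrected in the esterification itself. Mitsunobu reaction of F1 with tiglic acid 14 (PPh3, DIAD, THF, 0 °C) forms the C8–O bond with inversion and gives 15 directly.

## Further compounds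

F1 | step 8 | methyl (3R,4S,6R,7E)-10-bromo-3-[(4S)-2,2-dimethyl-1,3-dioxolan-4-yl]-4,6-dihydroxy-6-methyl-2-methylideneundeca-7,10-dienoate | COC(=O)C(=C)[C@@H]([C@H]1COC(C)(C)O1)[C@@H](O)C[C@@](C)(O)/C=C/CC(Br)=C
F2 | step 12 | (1R,3R,4E)-3-hydroxy-1-[(2S,3R)-2-(hydroxymethyl)-4-methylidene-5-oxooxolan-3-yl]-3-methyl-7-(4,4,5,5-tetramethyl-1,3,2-dioxaborolan-2-yl)octa-4,7-dien-1-yl (2E)-2-methylbut-2-enoate | C=C1C(=O)O[C@H](CO)[C@H]1[C@H](OC(=O)/C(C)=C/C)C[C@@](C)(O)/C=C/CC(=C)B1OC(C)(C)C(C)(C)O1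
F3 | step 12 | (1R,3R,4E)-1-[(2S,3R)-2-formyl-4-methylidene-5-oxooxolan-3-yl]-3-hydroxy-3-methyl-7-(4,4,5,5-tetramethyl-1,3,2-dioxaborolan-2-yl)octa-4,7-dien-1-yl (2E)-2-methylbut-2-enoate | C=C1C(=O)O[C@H](C=O)[C@H]1[C@H](OC(=O)/C(C)=C/C)C[C@@](C)(O)/C=C/CC(=C)B1OC(C)(C)C(C)(C)O1
F4 | step 13 | (3aR,4R,6R,7E,11S,11aS)-6,11-dihydroxy-6-methyl-3,10-dimethylidene-2-oxo-2,3,3a,4,5,6,9,10,11,11a-decahydrocyclodeca[b]furan-4-yl (2E)-2-methylbut-2-enoate | C=C1C(=O)O[C@H]2[C@H]1[C@H](OC(=O)/C(C)=C/C)C[C@@](C)(O)/C=C/CC(=C)[C@@H]2O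
F5 | step 13 | (3aR,4R,6R,7E,11R,11aS)-6,11-dihydroxy-6-methyl-3,10-dimethylidene-2-oxo-2,3,3a,4,5,6,9,10,11,11a-decahydrocyclodeca[b]furan-4-yl (2E)-2-methylbut-2-enoate | C=C1C(=O)O[C@H]2[C@H]1[C@H](OC(=O)/C(C)=C/C)C[C@@](C)(O)/C=C/CC(=C)[C@H]2O
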